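## The problem

The target 20 is a sesquineolignan made of three guaiacyl units. Rings A and B are joined through a 2-aryl-3-hydroxymethyl-2,3-dihydrobenzofuran (ring A on C2, methoxy on C7). C5 of ring B carries a propane-1,3-diol chain whose carbinol carbon (Cα) is bonded to ring B and whose central carbon (Cβ) bears ring C. There are four stereocentres in two pairs: C2/C3 (trans, 2S,3R) and Cα/Cβ (syn, 1S,2R on the propane chain). Within a pair one centre can direct the other, but the pairs lie para to each other across the flat ring B and cannot communicate, so absolute control must be introduced twice. Both oxygen-bearing benzylic carbons ionise easily: C2 is para to the ring-A oxygen and Cα is para to O1. Acid therefore opens quinone-methide-type pathways (epimerisation, ring opening, loss of formaldehyde from the 1,3-diol), the free phenols are oxidisable, and the benzylic C–O bonds can be hydrogenolysed. The feature that makes the plan possible is that ring B is a 5-substituted vanillin: its phenol oxygen is O1, the formyl carbon para to it is Cα, and the ortho carbon that is iodinated in commercial 5-iodovanillin is C3a. A 1-arylallyl group on O1 places the internal vinyl carbon five atoms from C3a, so a radical at C3a can close onto it to form C3–C3a, and the exocyclic carbon can take up the hydroxymethyl oxygen in the same event.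

## Retrosynthesis

**Unmasking (20 ⇐ 19 ⇐ 18).** The last two operations cut only protecting bonds: the two aryl O–benzyl bonds of 19 and, before that, the N–O bond of the alkoxyamine in 18. The benzyl ethers go last because free para-phenols would make C2 and Cα far more ionisable in the acidic N–O cleavage. The alkoxyamine is kept as the protecting group of the C3 hydroxymethyl throughout the side-chain work, so the oxygen introduced in the key step costs no separate protection.

**Side chain (18 ⇐ 17 ⇐ 8 + 14).** The Cα–Cβ bond is cut as an aldol between aldehyde 8 and the arylacetyl oxazolidinone 14; reduction of the imide in 17 gives the primary alcohol of 18. The neighbouring cuts are less attractive: C5–Cα would need a metalated dihydrobenzofuran and would leave Cα to substrate control, and Cβ–ring C would need a three-component coupling on the most advanced fragment. The aldol sets both centres at once, is reagent-controlled (so the remote C2/C3 pair does not matter), and uses the aldehyde ring B already has. The forward step must give the syn isomer with the (S)-auxiliary face selectivity.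

**Dihydrofuran ring (8 ⇐ 7).** The C3–C3a bond and the exocyclic CH2–O bond are cut together. This removes the ring, the C3 stereocentre and the alkoxyamine oxygen, and leaves the acyclic aryl allyl ether 7 with one stereocentre. A cut at O1–C2 would need acid and a free ring-A phenol; a cut at C2–C3 has no simple polar equivalent. The forward reaction must close 5-exo from the C3a radical, place the new CH2 group trans to ring A, and leave the aldehyde alone.

**Aryl allyl ether (7 ⇐ 4 + 5, through 6).** The C2–O1 bond is cut to the linear cinnamyl-type carbonate 4 and the phenoxide 6 of 5-iodovanillin 5. A branched-selective, enantioselective iridium allylic etherification sets C2 catalytically. An SN2 etherification of a preformed chiral carbinol is less attractive because this carbon is para-alkoxybenzylic and allylic and tends to ionise.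

**Ring-A fragment (4 ⇐ 3 ⇐ 2 ⇐ 1).** Carbonate 4 comes from allylic alcohol 3, which comes from the dibenzylated ester 2 of ferulic acid 1. These are functional-group changes only.

**Ring-C fragment (14 ⇐ 13 ⇐ 11 + 12; 11 ⇐ 10 ⇐ 9).** Imide 14 is the N-acylation product of auxiliary 12 with acid 11 via mixed anhydride 13. Acid 11 is O-benzylated homovanillic acid 9, reached through ester 10.

## Roads not taken

**Alternative 1:** The cut is O1–C2. An open-chain diol A2, with only the future C3 centre defined, would be treated with acid. Either carbinol epimer ionises to the ring-A para-quinone methide, and the ring-B phenol oxygen adds to C2 to give the bromo-dihydrobenzofuran A1.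
- Merits: the closure is stereoconvergent, only one centre needs asymmetric synthesis, no tin is used, and the trans ring forms under conditions that allow equilibration. On trans selectivity this road is probably more secure than a kinetic radical closure.
- Weak points: the one stereocentre of A2 is a benzylic CH between a carbinol and a CH2OH group. It still needs its own asymmetric synthesis, and under acid it can be lost by tautomerisation of the quinone methide or by formaldehyde loss. A1 carries bromine at C5, not a carbonyl, and has a free phenol and alcohol, so protection and a metalation or formylation are needed before the side chain can be attached. The acid step must precede any Cα carbinol.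
- Comparison: the chosen plan sets against the better trans control a neutral ring closure that delivers 8 with the aldehyde in place and the C3 oxygen already protected.

**Alternative 2:** The cut is the Cβ–carbonyl bond and the lactone C–O bond of A3. The trans-epoxide A4 would be carbonylated with [(salph)Al(THF)2][Co(CO)4] under CO. Cobaltate attack with inversion at the carbon bearing ring C, then acyl closure onto oxygen, gives the cis-β-lactone A3, and hydride reduction would give the syn 1,3-diol.
- Merits: both side-chain centres come stereospecifically from one epoxide, the step is catalytic and atom-economical, and no auxiliary is needed. For the side chain alone this is more elegant than the auxiliary aldol of the chosen plan.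
- Weak points: regioselectivity rests only on the electronic difference between a mesylated and a benzylated guaiacyl ring. Electron-rich diaryl epoxides tend to rearrange to carbonyl compounds under Lewis acid. The α-aryl cis-lactone A3 can epimerise or decarboxylate. Above all, ring B arrives as a plain guaiacyl unit, so the dihydrobenzofuran would have to be annulated later next to an acid-sensitive benzylic diol.
- Comparison: the chosen plan gives up the catalytic side-chain construction but solves the ring system first and then needs only a well-behaved aldol on 8.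

**Alternative 3:** The cuts are C5–Cα and Cβ–ring C. Bromide A6 would be lithiated and added to the (E)-alkenyl boronic ester A7. Pd(OAc)2 with a MandyPhos ligand and aryl triflate A8 would then trigger the 1,2-shift of ring B from boron to carbon, with ring C delivered to Cβ; oxidation gives A5.
- Merits: this is the most convergent road. Two C–C bonds and both side-chain centres are made in one catalytic step, and anti addition across the (E)-alkene gives the required syn relationship. In step economy for the side chain it is better than aldol plus auxiliary removal.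
- Weak points: β-substituted alkenyl boronates are the difficult substrate class for this coupling (direct cross-coupling competes). The electron-rich triflate A8 adds slowly to palladium. The lithium halide from the exchange can inhibit the catalyst. The most valuable fragment, A6, is used stoichiometrically in the least certain step. A6 itself still needs a synthesis of the trans-dihydrobenzofuran with a halide in place of the aldehyde, plus silyl protection.
- Comparison: the chosen plan is less convergent but exposes 8 only to a robust, reagent-controlled aldol.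

Key step: step 5

Assumption: the (Sa,Sc,Sc) antipode of the phosphoramidite is taken to give the (S)-ether 7, by the usual sense of induction with cinnamyl carbonates and heteroatom nucleophiles; if the sense is the reverse, the (Ra,Rc,Rc) ligand is used and nothing else changes.

## Route

Step 1
Reactants: 1 ferulic acid
Product: 2 benzyl (E)-3-(4-benzyloxy-3-methoxyphenyl)acrylate
Conditions: BnBr (2.5 equiv), K2CO3, DMF, 60 °C
Reagents that add atoms: benzyl bromide, BrCc1ccccc1
Why: Williamson-type O-alkylation of both the phenoxide and the carboxylate in one flask; the benzyl ester only makes the acid reducible and is lost in step 2.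

Step 2
Reactants: 2 benzyl (E)-3-(4-benzyloxy-3-methoxyphenyl)acrylate
Product: 3 (E)-3-(4-benzyloxy-3-methoxyphenyl)prop-2-en-1-ol
Conditions: iBu2AlH (2.5 equiv), CH2Cl2, −78 to 0 °C; aq. potassium sodium tartrate
Reagents that add atoms: none
Why: 1,2-reduction of an enoate to the allylic alcohol by the aluminium hydride; the (E)-alkene and the aryl benzyl ether are not touched.

Step 3
Reactants: 3 (E)-3-(4-benzyloxy-3-methoxyphenyl)prop-2-en-1-ol
Product: 4 (E)-3-(4-benzyloxy-3-methoxyphenyl)allyl methyl carbonate
Conditions: ClCO2Me, pyridine, CH2Cl2, 0 °C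
Reagents that add atoms: methyl chloroformate, COC(=O)Cl
Why: O-acylation of a primary allylic alcohol with a chloroformate; the methyl carbonate is the standard leaving group for iridium-catalysed allylic substitution.

Step 4
Reactants: 4 (E)-3-(4-benzyloxy-3-methoxyphenyl)allyl methyl carbonate; 5 5-iodovanillin (4-hydroxy-3-iodo-5-methoxybenzaldehyde)
Product: 7 (S)-4-{[1-(4-benzyloxy-3-methoxyphenyl)prop-2-en-1-yl]oxy}-3-iodo-5-methoxybenzaldehyde, via sodium phenoxide 6 (not isolated)
Conditions: 5 (1.5 equiv), NaH, THF, 0 °C; then 4, [Ir(cod)Cl]2 (2 mol %), (Sa,Sc,Sc)-O,O'-(1,1'-binaphthyl-2,2'-diyl)-N,N-bis(1-phenylethyl)phosphoramidite (4 mol %), THF, 50 °C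
Reagents that add atoms: none
Why: Iridium-catalysed asymmetric allylic etherification of a cinnamyl-type carbonate with an alkali aryloxide: the cyclometalated iridium–phosphoramidite catalyst ionises 4 to an allyl complex that the aryloxide should attack at the aryl-substituted terminus, so C2 is set by the catalyst. Both ortho positions of ring B are substituted, so aromatic Claisen rearrangement of 7 has no productive outlet.

Step 5
Reactants: 7 (S)-4-{[1-(4-benzyloxy-3-methoxyphenyl)prop-2-en-1-yl]oxy}-3-iodo-5-methoxybenzaldehyde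
Product: 8 (2S,3R)-2-(4-benzyloxy-3-methoxyphenyl)-7-methoxy-3-[(2,2,6,6-tetramethylpiperidin-1-yloxy)methyl]-2,3-dihydrobenzofuran-5-carbaldehyde
Conditions: Bu3SnH (3 equiv, in portions), TEMPO (6 equiv), PhH (0.05 M), 70 °C
Reagents that add atoms: TEMPO (2,2,6,6-tetramethylpiperidin-1-oxyl), CC1(C)CCCC(C)(C)N1[O]
Why: TEMPO abstracts hydrogen from Bu3SnH to give Bu3Sn•, which removes the iodine atom of 7 and leaves a σ-radical at C3a. That radical adds to the internal vinyl carbon on C2 in a 5-exo-trig closure, forming C3–C3a and the dihydrofuran ring, and the exocyclic primary radical is captured by TEMPO at a near diffusion-controlled rate, forming the CH2–O bond. The closest known reaction type is the tin-hydride-mediated aryl radical 5-exo-trig cyclisation of ortho-halophenyl allyl ethers with nitroxide trapping of the cyclised radical. C3 is the only new stereocentre and is controlled by C2: in the chair-like transition state ring A lies pseudo-equatorial, so the new CH2 group ends trans to it, giving (2S,3R). Closure must outrun every other fate of the aryl radical; ring closure of 2-allyloxyphenyl radicals is among the fastest radical cyclisations, dilution keeps TEMPO from intercepting the aryl radical first, and transfer of the C2 hydrogen to C3a would be a strained 1,4-shift. 5-Exo attack is preferred over 6-endo because the tether runs through the sp2 carbons C3a and C7a and the alkene is terminal. Fast TEMPO capture should also prevent neophyl-type ring expansion of the primary radical and its reduction to a methyl group. The C5 aldehyde, the benzyl ether and the C2 centre should be inert under these neutral conditions.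

Step 6
Reactants: 9 homovanillic acid (2-(4-hydroxy-3-methoxyphenyl)acetic acid)
Product: 11 2-(4-benzyloxy-3-methoxyphenyl)acetic acid, via benzyl ester 10 (not isolated)
Conditions: BnBr (2.4 equiv), K2CO3, acetone, reflux; then aq. NaOH, MeOH, reflux; HCl
Reagents that add atoms: benzyl bromide, BrCc1ccccc1; sodium hydroxide, [Na+].[OH-]
Why: Williamson O-benzylation of phenol and carboxylate followed by saponification of the benzyl ester in the same flask; the aryl benzyl ether is stable to hydroxide.

Step 7
Reactants: 11 2-(4-benzyloxy-3-methoxyphenyl)acetic acid; 12 (S)-4-benzyl-2-oxazolidinone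
Product: 14 (S)-4-benzyl-3-[2-(4-benzyloxy-3-methoxyphenyl)acetyl]oxazolidin-2-one, via mixed pivalic anhydride 13 (not isolated)
Conditions: PivCl, Et3N, THF, −20 °C; then 12, LiCl, −20 °C to rt
Reagents that add atoms: none
Why: Mixed-anhydride N-acylation of the oxazolidinone; the nucleophile attacks the unhindered arylacetyl carbonyl, not the pivaloyl one.

Step 8
Reactants: 8 (2S,3R)-2-(4-benzyloxy-3-methoxyphenyl)-7-methoxy-3-[(2,2,6,6-tetramethylpiperidin-1-yloxy)methyl]-2,3-dihydrobenzofuran-5-carbaldehyde; 14 (S)-4-benzyl-3-[2-(4-benzyloxy-3-methoxyphenyl)acetyl]oxazolidin-2-one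
Product: 17 (S)-4-benzyl-3-[(2S,3S)-2-(4-benzyloxy-3-methoxyphenyl)-3-hydroxy-3-{(2S,3R)-2-(4-benzyloxy-3-methoxyphenyl)-7-methoxy-3-[(2,2,6,6-tetramethylpiperidin-1-yloxy)methyl]-2,3-dihydrobenzofuran-5-yl}propanoyl]oxazolidin-2-one, via dibutylboron Z-enolate 15 (not isolated), via dibutylboron aldolate 16 (not isolated)
Conditions: 14 (1.3 equiv), Bu2BOTf, iPr2NEt, CH2Cl2, −78 to 0 °C; then 8, −78 to 0 °C; aq. NaH2PO4/Na2HPO4 (pH 7), MeOH, H2O2, 0 °C
Reagents that add atoms: none
Why: Evans syn-aldol: soft enolisation gives the Z-boron enolate, the closed chair transition state gives the syn relationship of Cα and Cβ, and the benzyl group of the auxiliary blocks one enolate face, so the (2S,3S)-adduct should form by reagent control regardless of the remote C2/C3 pair. The hindered alkoxyamine and the benzyl ethers are inert to the boron triflate at low temperature.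

Step 9
Reactants: 17 the aldol adduct of step 8
Product: 18 (1S,2R)-2-(4-benzyloxy-3-methoxyphenyl)-1-{(2S,3R)-2-(4-benzyloxy-3-methoxyphenyl)-7-methoxy-3-[(2,2,6,6-tetramethylpiperidin-1-yloxy)methyl]-2,3-dihydrobenzofuran-5-yl}propane-1,3-diol
Conditions: LiBH4, MeOH (1.2 equiv), THF, 0 °C
Reagents that add atoms: none
Why: Reductive removal of the oxazolidinone: borohydride attacks the exocyclic imide carbonyl and gives the primary alcohol while 12 is released for recovery; the cold, weakly basic medium should leave the Cβ–H centre unchanged.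

Step 10
Reactants: 18 the alkoxyamine diol of step 9
Product: 19 (1S,2R)-2-(4-benzyloxy-3-methoxyphenyl)-1-[(2S,3R)-2-(4-benzyloxy-3-methoxyphenyl)-3-(hydroxymethyl)-7-methoxy-2,3-dihydrobenzofuran-5-yl]propane-1,3-diol
Conditions: Zn dust, AcOH/THF/H2O (3:1:1), 50 °C
Reagents that add atoms: none
Why: Reductive N–O cleavage of an O-alkyl hydroxylamine by zinc in acetic acid, the standard release of an alcohol from a TEMPO adduct. It is run while both phenols are still benzylated, which keeps C2 and Cα from ionising in the acid.

Step 11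
Reactants: 19 the bis-benzyl triol of step 10
Product: 20 (1S,2R)-1-[(2S,3R)-2-(4-hydroxy-3-methoxyphenyl)-3-(hydroxymethyl)-7-methoxy-2,3-dihydrobenzofuran-5-yl]-2-(4-hydroxy-3-methoxyphenyl)propane-1,3-diol
Conditions: H2 (1 atm), 10% Pd/C, EtOAc/MeOH, rt
Reagents that add atoms: none
Why: Catalytic hydrogenolysis of two aryl benzyl ethers, which cleave much faster than the benzylic C–O bonds at C2 and Cα, so the reaction is stopped after two equivalents of hydrogen; the medium is neutral.

## Compound list

1 | ferulic acid | COc1cc(/C=C/C(=O)O)ccc1O | starting material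
2 | benzyl (E)-3-(4-benzyloxy-3-methoxyphenyl)acrylate | COc1cc(/C=C/C(=O)OCc2ccccc2)ccc1OCc1ccccc1 | intermediate
3 | (E)-3-(4-benzyloxy-3-methoxyphenyl)prop-2-en-1-ol | COc1cc(/C=C/CO)ccc1OCc1ccccc1 | intermediate
4 | (E)-3-(4-benzyloxy-3-methoxyphenyl)allyl methyl carbonate | COc1cc(/C=C/COC(=O)OC)ccc1OCc1ccccc1 | intermediate
5 | 5-iodovanillin | COc1cc(C=O)cc(I)c1O | starting material
6 | sodium 4-formyl-2-iodo-6-methoxyphenolate (not isolated) | COc1cc(C=O)cc(I)c1[O-].[Na+] | intermediate
7 | (S)-4-{[1-(4-benzyloxy-3-methoxyphenyl)prop-2-en-1-yl]oxy}-3-iodo-5-methoxybenzaldehyde | COc1cc([C@H](C=C)Oc2c(I)cc(C=O)cc2OC)ccc1OCc1ccccc1 | intermediate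
8 | (2S,3R)-2-(4-benzyloxy-3-methoxyphenyl)-7-methoxy-3-[(2,2,6,6-tetramethylpiperidin-1-yloxy)methyl]-2,3-dihydrobenzofuran-5-carbaldehyde | COc1cc([C@H]2Oc3c(OC)cc(C=O)cc3[C@@H]2CON4C(C)(C)CCCC4(C)C)ccc1OCc1ccccc1 | intermediate
9 | homovanillic acid | COc1cc(CC(=O)O)ccc1O | starting material
10 | benzyl 2-(4-benzyloxy-3-methoxyphenyl)acetate (not isolated) | COc1cc(CC(=O)OCc2ccccc2)ccc1OCc1ccccc1 | intermediate
11 | 2-(4-benzyloxy-3-methoxyphenyl)acetic acid | COc1cc(CC(=O)O)ccc1OCc1ccccc1 | intermediate
12 | (S)-4-benzyl-2-oxazolidinone | O=C1N[C@@H](Cc2ccccc2)CO1 | starting material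
13 | 2-(4-benzyloxy-3-methoxyphenyl)acetic pivalic anhydride (not isolated) | COc1cc(CC(=O)OC(=O)C(C)(C)C)ccc1OCc1ccccc1 | intermediate
14 | (S)-4-benzyl-3-[2-(4-benzyloxy-3-methoxyphenyl)acetyl]oxazolidin-2-one | COc1cc(CC(=O)N2[C@@H](Cc3ccccc3)COC2=O)ccc1OCc1ccccc1 | intermediate
15 | dibutylboron (Z)-enolate of 14 (not isolated) | COc1cc(/C=C(\OB(CCCC)CCCC)N2[C@@H](Cc3ccccc3)COC2=O)ccc1OCc1ccccc1 | intermediate
16 | O-dibutylboryl aldolate of 17 (not isolated) | COc1cc([C@H]2Oc3c(OC)cc([C@@H](OB(CCCC)CCCC)[C@@H](C(=O)N4[C@@H](Cc5ccccc5)COC4=O)c4ccc(OCc5ccccc5)c(OC)c4)cc3[C@@H]2CON4C(C)(C)CCCC4(C)C)ccc1OCc1ccccc1 | intermediate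
17 | (S)-4-benzyl-3-[(2S,3S)-2-(4-benzyloxy-3-methoxyphenyl)-3-hydroxy-3-{(2S,3R)-2-(4-benzyloxy-3-methoxyphenyl)-7-methoxy-3-[(2,2,6,6-tetramethylpiperidin-1-yloxy)methyl]-2,3-dihydrobenzofuran-5-yl}propanoyl]oxazolidin-2-one | COc1cc([C@H]2Oc3c(OC)cc([C@@H](O)[C@@H](C(=O)N4[C@@H](Cc5ccccc5)COC4=O)c4ccc(OCc5ccccc5)c(OC)c4)cc3[C@@H]2CON4C(C)(C)CCCC4(C)C)ccc1OCc1ccccc1 | intermediate
18 | (1S,2R)-2-(4-benzyloxy-3-methoxyphenyl)-1-{(2S,3R)-2-(4-benzyloxy-3-methoxyphenyl)-7-methoxy-3-[(2,2,6,6-tetramethylpiperidin-1-yloxy)methyl]-2,3-dihydrobenzofuran-5-yl}propane-1,3-diol | COc1cc([C@H]2Oc3c(OC)cc([C@@H](O)[C@@H](CO)c4ccc(OCc5ccccc5)c(OC)c4)cc3[C@@H]2CON4C(C)(C)CCCC4(C)C)ccc1OCc1ccccc1 | intermediate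
19 | (1S,2R)-2-(4-benzyloxy-3-methoxyphenyl)-1-[(2S,3R)-2-(4-benzyloxy-3-methoxyphenyl)-3-(hydroxymethyl)-7-methoxy-2,3-dihydrobenzofuran-5-yl]propane-1,3-diol | COc1cc([C@H]2Oc3c(OC)cc([C@@H](O)[C@@H](CO)c4ccc(OCc5ccccc5)c(OC)c4)cc3[C@@H]2CO)ccc1OCc1ccccc1 | intermediate
20 | (1S,2R)-1-[(2S,3R)-2-(4-hydroxy-3-methoxyphenyl)-3-(hydroxymethyl)-7-methoxy-2,3-dihydrobenzofuran-5-yl]-2-(4-hydroxy-3-methoxyphenyl)propane-1,3-diol | COc1cc([C@H]2Oc3c(OC)cc([C@@H](O)[C@@H](CO)c4ccc(O)c(OC)c4)cc3[C@@H]2CO)ccc1O | target

## Step count and least certain steps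

Total: 11 steps. Longest linear sequence: 9 steps (steps 1–5 and 8–11, from ferulic acid); the ring-C branch (steps 6 and 7) joins at step 8.

**Step 5 (key step).**
- What may go wrong: incomplete trans control at C3. The aryl-radical transition state is flattened by the two sp2 ring atoms, so the pseudo-equatorial preference of ring A may be modest and some cis ring may form. Chain efficiency may also be low, because TEMPO consumes stannyl radicals.
- Fallback: this replaces kinetic control by equilibration. It sets out from 18, carried forward as the mixture of C3 epimers, and returns at 19. Oxidation with mCPBA (CH2Cl2, 0 °C) turns the alkoxyamine into the C3 aldehyde by N-oxidation and elimination. This gives (2S,3R)-2-(4-benzyloxy-3-methoxyphenyl)-5-[(1S,2R)-2-(4-benzyloxy-3-methoxyphenyl)-1,3-dihydroxypropyl]-7-methoxy-2,3-dihydrobenzofuran-3-carbaldehyde F3 from the cis material and (2S,3S)-2-(4-benzyloxy-3-methoxyphenyl)-5-[(1S,2R)-2-(4-benzyloxy-3-methoxyphenyl)-1,3-dihydroxypropyl]-7-methoxy-2,3-dihydrobenzofuran-3-carbaldehyde F4 from the trans material. Catalytic DBU at 0 °C should epimerise F3 at the now acidic C3–H to the more stable trans aldehyde F4, with the temperature kept low to avoid β-elimination of the aryloxide. NaBH4 in MeOH then gives 19. This also bypasses step 10.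

**Step 4.**
- What may go wrong: slow capture of the allyl complex by a 2,6-disubstituted, formyl-deactivated aryloxide, and re-ionisation of the product by the catalyst (good aryloxide leaving group on an electron-rich benzylic carbon). Both would erode enantiomeric purity and leak material to the linear ether.
- Fallback: this separates the asymmetric C–O bond formation from the aryl ether formation. It sets out from 4 and returns at 7. Carbonate 4 is treated with Et3SiOK, [Ir(cod)Cl]2 and the (Ra,Rc,Rc) ligand in CH2Cl2, a known branched-selective allylic substitution with a small oxygen nucleophile, to give (R)-[1-(4-benzyloxy-3-methoxyphenyl)allyloxy]triethylsilane F1. Bu4NF releases (R)-1-(4-benzyloxy-3-methoxyphenyl)prop-2-en-1-ol F2. Mitsunobu etherification of F2 with 5 (PPh3, DIAD, toluene, −20 °C) should give 7 with inversion; the cold, non-polar medium is chosen to hold back ionisation of the benzylic centre.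

**Step 8.**
- What may go wrong: leakage to the Cα epimer. The aryl-stabilised enolate is less nucleophilic and the aldehyde is electron-rich, so the addition may need warmer conditions at which the closed transition state is less strictly followed; partial retro-aldol during work-up is also possible.
- Fallback: Cα is set by hydride delivery instead of the aldol geometry. It sets out from 17 (the crude adduct with its Cα epimer) and returns at 17. Dess–Martin periodinane in CH2Cl2 oxidises both epimers to the single β-keto imide (S)-4-benzyl-3-[(2S)-2-(4-benzyloxy-3-methoxyphenyl)-3-{(2S,3R)-2-(4-benzyloxy-3-methoxyphenyl)-7-methoxy-3-[(2,2,6,6-tetramethylpiperidin-1-yloxy)methyl]-2,3-dihydrobenzofuran-5-yl}-3-oxopropanoyl]oxazolidin-2-one F5. Its Cβ configuration comes from the auxiliary-controlled enolate face and is protected from enolisation by allylic strain. Chelation-controlled reduction with Zn(BH4)2 (CH2Cl2/Et2O, −20 °C) should then give the syn alcohol 17.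

**Step 10.**
- What may go wrong: acid-promoted ionisation at Cα (epimerisation, acetolysis, or loss of formaldehyde from the 1,3-diol) and partial O-acetylation during the warm acetic acid reduction.
- Fallback: the N–O bond is cleaved before the side chain exists. It sets out from 8 and returns at 19. Zn dust in AcOH/THF/H2O with 8, whose ring B is deactivated by the aldehyde, gives (2S,3R)-2-(4-benzyloxy-3-methoxyphenyl)-3-(hydroxymethyl)-7-methoxy-2,3-dihydrobenzofuran-5-carbaldehyde F6. TBSCl and imidazole in DMF give (2S,3R)-2-(4-benzyloxy-3-methoxyphenyl)-3-[(tert-butyldimethylsilyloxy)methyl]-7-methoxy-2,3-dihydrobenzofuran-5-carbaldehyde F7. Aldol addition of enolate 15 under the conditions of step 8 passes through the O-dibutylboryl aldolate of the silyl-protected adduct F8 and gives (S)-4-benzyl-3-[(2S,3S)-2-(4-benzyloxy-3-methoxyphenyl)-3-{(2S,3R)-2-(4-benzyloxy-3-methoxyphenyl)-3-[(tert-butyldimethylsilyloxy)methyl]-7-methoxy-2,3-dihydrobenzofuran-5-yl}-3-hydroxypropanoyl]oxazolidin-2-one F9. LiBH4 gives (1S,2R)-2-(4-benzyloxy-3-methoxyphenyl)-1-{(2S,3R)-2-(4-benzyloxy-3-methoxyphenyl)-3-[(tert-butyldimethylsilyloxy)methyl]-7-methoxy-2,3-dihydrobenzofuran-5-yl}propane-1,3-diol F10, and Bu4NF in THF removes the silyl group to give 19.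

## Further compounds

F1 | step 4 | (R)-[1-(4-benzyloxy-3-methoxyphenyl)allyloxy]triethylsilane | COc1cc([C@@H](C=C)O[Si](CC)(CC)CC)ccc1OCc1ccccc1
F2 | step 4 | (R)-1-(4-benzyloxy-3-methoxyphenyl)prop-2-en-1-ol | COc1cc([C@@H](C=C)O)ccc1OCc1ccccc1
F3 | step 5 | (2S,3R)-2-(4-benzyloxy-3-methoxyphenyl)-5-[(1S,2R)-2-(4-benzyloxy-3-methoxyphenyl)-1,3-dihydroxypropyl]-7-methoxy-2,3-dihydrobenzofuran-3-carbaldehyde (cis ring) | COc1cc([C@H]2Oc3c(OC)cc([C@@H](O)[C@@H](CO)c4ccc(OCc5ccccc5)c(OC)c4)cc3[C@H]2C=O)ccc1OCc1ccccc1
F4 | step 5 | (2S,3S)-2-(4-benzyloxy-3-methoxyphenyl)-5-[(1S,2R)-2-(4-benzyloxy-3-methoxyphenyl)-1,3-dihydroxypropyl]-7-methoxy-2,3-dihydrobenzofuran-3-carbaldehyde (trans ring) | COc1cc([C@H]2Oc3c(OC)cc([C@@H](O)[C@@H](CO)c4ccc(OCc5ccccc5)c(OC)c4)cc3[C@@H]2C=O)ccc1OCc1ccccc1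
F5 | step 8 | (S)-4-benzyl-3-[(2S)-2-(4-benzyloxy-3-methoxyphenyl)-3-{(2S,3R)-2-(4-benzyloxy-3-methoxyphenyl)-7-methoxy-3-[(2,2,6,6-tetramethylpiperidin-1-yloxy)methyl]-2,3-dihydrobenzofuran-5-yl}-3-oxopropanoyl]oxazolidin-2-one | COc1cc([C@H]2Oc3c(OC)cc(C(=O)[C@@H](C(=O)N4[C@@H](Cc5ccccc5)COC4=O)c4ccc(OCc5ccccc5)c(OC)c4)cc3[C@@H]2CON4C(C)(C)CCCC4(C)C)ccc1OCc1ccccc1
F6 | step 10 | (2S,3R)-2-(4-benzyloxy-3-methoxyphenyl)-3-(hydroxymethyl)-7-methoxy-2,3-dihydrobenzofuran-5-carbaldehyde | COc1cc([C@H]2Oc3c(OC)cc(C=O)cc3[C@@H]2CO)ccc1OCc1ccccc1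
F7 | step 10 | (2S,3R)-2-(4-benzyloxy-3-methoxyphenyl)-3-[(tert-butyldimethylsilyloxy)methyl]-7-methoxy-2,3-dihydrobenzofuran-5-carbaldehyde | COc1cc([C@H]2Oc3c(OC)cc(C=O)cc3[C@@H]2CO[Si](C)(C)C(C)(C)C)ccc1OCc1ccccc1
F8 | step 10 | O-dibutylboryl aldolate of the silyl-protected adduct F9 | COc1cc([C@H]2Oc3c(OC)cc([C@@H](OB(CCCC)CCCC)[C@@H](C(=O)N4[C@@H](Cc5ccccc5)COC4=O)c4ccc(OCc5ccccc5)c(OC)c4)cc3[C@@H]2CO[Si](C)(C)C(C)(C)C)ccc1OCc1ccccc1
F9 | step 10 | (S)-4-benzyl-3-[(2S,3S)-2-(4-benzyloxy-3-methoxyphenyl)-3-{(2S,3R)-2-(4-benzyloxy-3-methoxyphenyl)-3-[(tert-butyldimethylsilyloxy)methyl]-7-methoxy-2,3-dihydrobenzofuran-5-yl}-3-hydroxypropanoyl]oxazolidin-2-one | COc1cc([C@H]2Oc3c(OC)cc([C@@H](O)[C@@H](C(=O)N4[C@@H](Cc5ccccc5)COC4=O)c4ccc(OCc5ccccc5)c(OC)c4)cc3[C@@H]2CO[Si](C)(C)C(C)(C)C)ccc1OCc1ccccc1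
F10 | step 10 | (1S,2R)-2-(4-benzyloxy-3-methoxyphenyl)-1-{(2S,3R)-2-(4-benzyloxy-3-methoxyphenyl)-3-[(tert-butyldimethylsilyloxy)methyl]-7-methoxy-2,3-dihydrobenzofuran-5-yl}propane-1,3-diol | COc1cc([C@H]2Oc3c(OC)cc([C@@H](O)[C@@H](CO)c4ccc(OCc5ccccc5)c(OC)c4)cc3[C@@H]2CO[Si](C)(C)C(C)(C)C)ccc1OCc1ccccc1
A1 | alternative 1 | (2S,3R)-5-bromo-2-(4-hydroxy-3-methoxyphenyl)-3-(hydroxymethyl)-7-methoxy-2,3-dihydrobenzofuran | COc1cc([C@H]2Oc3c(OC)cc(Br)cc3[C@@H]2CO)ccc1O
A2 | alternative 1 | (2R)-2-(5-bromo-2-hydroxy-3-methoxyphenyl)-1-(4-hydroxy-3-methoxyphenyl)propane-1,3-diol (both C1 epimers) | COc1cc(C(O)[C@@H](CO)c2cc(Br)cc(OC)c2O)ccc1O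
A3 | alternative 2 | (3S,4S)-3-(4-benzyloxy-3-methoxyphenyl)-4-[3-methoxy-4-(methanesulfonyloxy)phenyl]oxetan-2-one (cis) | COc1cc([C@H]2OC(=O)[C@H]2c2ccc(OCc3ccccc3)c(OC)c2)ccc1OS(C)(=O)=O
A4 | alternative 2 | (2R,3R)-2-(4-benzyloxy-3-methoxyphenyl)-3-[3-methoxy-4-(methanesulfonyloxy)phenyl]oxirane (trans) | COc1cc([C@H]2O[C@@H]2c2ccc(OCc3ccccc3)c(OC)c2)ccc1OS(C)(=O)=O
A5 | alternative 3 | (1S,2R)-2-(4-benzyloxy-3-methoxyphenyl)-1-{(2S,3R)-2-(4-benzyloxy-3-methoxyphenyl)-3-[(tert-butyldimethylsilyloxy)methyl]-7-methoxy-2,3-dihydrobenzofuran-5-yl}-3-(tert-butyldimethylsilyloxy)propan-1-ol | COc1cc([C@H]2Oc3c(OC)cc([C@@H](O)[C@@H](CO[Si](C)(C)C(C)(C)C)c4ccc(OCc5ccccc5)c(OC)c4)cc3[C@@H]2CO[Si](C)(C)C(C)(C)C)ccc1OCc1ccccc1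
A6 | alternative 3 | (2S,3R)-2-(4-benzyloxy-3-methoxyphenyl)-5-bromo-3-[(tert-butyldimethylsilyloxy)methyl]-7-methoxy-2,3-dihydrobenzofuran | COc1cc([C@H]2Oc3c(OC)cc(Br)cc3[C@@H]2CO[Si](C)(C)C(C)(C)C)ccc1OCc1ccccc1
A7 | alternative 3 | tert-butyldimethyl{[(E)-3-(4,4,5,5-tetramethyl-1,3,2-dioxaborolan-2-yl)allyl]oxy}silane | CC(C)(C)[Si](C)(C)OC/C=C/B1OC(C)(C)C(C)(C)O1
A8 | alternative 3 | 4-benzyloxy-3-methoxyphenyl trifluoromethanesulfonate | COc1cc(OS(=O)(=O)C(F)(F)F)ccc1OCc1ccccc1
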